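**Retrosynthetic overview**
- The dihydropyran ring F on ring A is cut last, at O5–C(CH3)2 and C6CH2–CH2. This leads back to an o-quinone methide (C5=O, C6=CH2) plus isobutene; the methylene is put on C6 in the same flask from CH2=NMe2+ (three-component Mannich/oxa-[4+2] cascade).
- Enabling feature: C6 is the only unsubstituted carbon of ring A and lies between C5–OH and C7–O and para to O1 (phloroglucinol pattern). It is therefore the most nucleophilic CH, and its aminomethyl derivative ionises readily to the quinone methide. With O7 capped and C8 carrying the prenyl group only O5 can close, and the geminal methyl groups of isobutene fix the orientation.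
- C8 prenyl: Eu(fod)3-catalysed para-Claisen–Cope shift of a 5-O-prenyl ether, which also frees the 5-OH for the key step. Chromene ring E: prenal annulation onto C3'/O4'.
- Furan ring D: DDQ oxidative O2'–C2 closure of a 2'-hydroxyisoflavone. C3–C1' bond: Suzuki–Miyaura coupling of a 3-iodochromone (from 2,4,6-trihydroxyacetophenone) with a ring-B boronate (from 5-bromo-2,4-dihydroxybenzaldehyde).
- Ring order: A and B bought; then C (pyranone), D (furan), E (chromene pyran), F (dihydropyran, key step); two MOM ethers come off last.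

Key step: step 13

Remark: the target has no stereocentre. Names use flavonoid numbering (O1, C2 to C8a, primes for ring B); "coumaronochromone" is 11H-benzofuro[2,3-b]chromen-11-one, whose furan oxygen joins C2 to C2'; prenyl is 3-methylbut-2-en-1-yl, MOM is methoxymethyl, TBS is tert-butyldimethylsilyl.

Step 1
Reactants: 1 2,4,6-trihydroxyacetophenone
Product: 2 1-[2,6-dihydroxy-4-(methoxymethoxy)phenyl]ethanone
Conditions: MOMCl (1.05 equiv), i-Pr2NEt, CH2Cl2, 0 °C
Reagents that add atoms: chloromethyl methyl ether (MOMCl), COCCl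
Why: Williamson-type O-alkylation; the para hydroxyl is the most acidic and the only one not hydrogen-bonded to the acetyl group, so one equivalent of MOMCl should cap it selectively and leave a C2-symmetric phenol whose pyranone closure cannot give regioisomers.

Step 2
Reactants: 2 1-[2,6-dihydroxy-4-(methoxymethoxy)phenyl]ethanone
Product: 3 (E)-1-[2,6-dihydroxy-4-(methoxymethoxy)phenyl]-3-(dimethylamino)prop-2-en-1-one
Conditions: DMF-DMA, toluene, 90 °C
Reagents that add atoms: N,N-dimethylformamide dimethyl acetal, COC(OC)N(C)C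
Why: enaminone formation by condensation of the acetyl methyl group with the formamide acetal is standard for o-hydroxyacetophenones and should give the E isomer under thermodynamic control.

Step 3
Reactants: 3 (E)-1-[2,6-dihydroxy-4-(methoxymethoxy)phenyl]-3-(dimethylamino)prop-2-en-1-one
Product: 4 5-hydroxy-3-iodo-7-(methoxymethoxy)-4H-chromen-4-one
Conditions: I2, pyridine, CHCl3, rt
Reagents that add atoms: iodine, II
Why: iodine-mediated cyclisation of an o-hydroxyaryl enaminone (α-iodination, 6-endo closure by the phenol, loss of dimethylamine) should give the 3-iodochromone as a single product because the two ortho hydroxyls are equivalent, with pyridine shielding the MOM ether from acid.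

Step 4
Reactants: 4 5-hydroxy-3-iodo-7-(methoxymethoxy)-4H-chromen-4-one
Product: 5 3-iodo-7-(methoxymethoxy)-5-[(3-methylbut-2-en-1-yl)oxy]-4H-chromen-4-one
Conditions: prenyl bromide, K2CO3, DMF, 50 °C
Reagents that add atoms: 1-bromo-3-methylbut-2-ene (prenyl bromide), CC(C)=CCBr
Why: Williamson etherification of the chelated 5-OH, the only hydroxyl present, with the reactive allylic bromide should give the 5-O-prenyl ether that later delivers the C8 prenyl group.

Step 5
Reactants: 6 5-bromo-2,4-dihydroxybenzaldehyde
Product: 7 5-bromo-2,4-bis[(tert-butyldimethylsilyl)oxy]benzaldehyde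
Conditions: TBSCl, imidazole, DMF, rt
Reagents that add atoms: tert-butyldimethylsilyl chloride, CC(C)(C)[Si](C)(C)Cl
Why: imidazole-promoted silyl ether formation should cap both phenols with groups that can later be removed without touching MOM ethers.

Step 6
Reactants: 7 5-bromo-2,4-bis[(tert-butyldimethylsilyl)oxy]benzaldehyde
Product: 9 5-bromo-2,4-bis[(tert-butyldimethylsilyl)oxy]phenol, via aryl formate 8 (not isolated)
Conditions: mCPBA, CH2Cl2, 0 °C to rt; then MeOH, Et3N (cat.), 0 °C
Reagents that add atoms: 3-chloroperoxybenzoic acid (mCPBA), OOC(=O)c1cccc(Cl)c1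
Why: Baeyer–Villiger oxidation of the electron-rich benzaldehyde (aryl migration favoured by the ortho and para silyloxy groups) should give the formate, which methanol transesterifies under almost neutral conditions so that no phenoxide forms and no silyl group migrates to the new hydroxyl.

Step 7
Reactants: 9 5-bromo-2,4-bis[(tert-butyldimethylsilyl)oxy]phenol
Product: 10 1-bromo-2,4-bis[(tert-butyldimethylsilyl)oxy]-5-(methoxymethoxy)benzene
Conditions: MOMCl, i-Pr2NEt, CH2Cl2, 0 °C
Reagents that add atoms: chloromethyl methyl ether (MOMCl), COCCl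
Why: Williamson-type O-alkylation of the only free phenol under amine-base conditions should give the MOM ether and so differentiate O5' from the two silyl-protected oxygens.

Step 8
Reactants: 10 1-bromo-2,4-bis[(tert-butyldimethylsilyl)oxy]-5-(methoxymethoxy)benzene
Product: 11 2-{2,4-bis[(tert-butyldimethylsilyl)oxy]-5-(methoxymethoxy)phenyl}-4,4,5,5-tetramethyl-1,3,2-dioxaborolane
Conditions: B2pin2, Pd(dppf)Cl2 (cat.), KOAc, 1,4-dioxane, 90 °C
Reagents that add atoms: bis(pinacolato)diboron, CC1(C)OB(OC1(C)C)B1OC(C)(C)C(C)(C)O1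
Why: Miyaura borylation of the aryl bromide should give the pinacol boronate, the silyl and MOM ethers being inert to KOAc.

Step 9
Reactants: 5 3-iodo-7-(methoxymethoxy)-5-[(3-methylbut-2-en-1-yl)oxy]-4H-chromen-4-one; 11 2-{2,4-bis[(tert-butyldimethylsilyl)oxy]-5-(methoxymethoxy)phenyl}-4,4,5,5-tetramethyl-1,3,2-dioxaborolane
Product: 13 3-[2,4-dihydroxy-5-(methoxymethoxy)phenyl]-7-(methoxymethoxy)-5-(prenyloxy)-4H-chromen-4-one, via bis-silyl isoflavone 12 (not isolated)
Conditions: Pd(dppf)Cl2 (cat.), K2CO3, 1,4-dioxane/H2O, 80 °C, argon; then MeOH, rt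
Reagents that add atoms: none
Why: Suzuki–Miyaura coupling at the C3–I bond should form the C3–C1' bond (the usual isoflavone synthesis from 3-iodochromones), after which base-mediated methanolysis cleaves the two phenolic silyl ethers while MOM and prenyl ethers stay.

Step 10
Reactants: 13 3-[2,4-dihydroxy-5-(methoxymethoxy)phenyl]-7-(methoxymethoxy)-5-(prenyloxy)-4H-chromen-4-one
Product: 14 4'-hydroxy-7,5'-bis(methoxymethoxy)-5-(prenyloxy)coumaronochromone
Conditions: DDQ (1.2 equiv), anhydrous 1,4-dioxane, rt to 50 °C
Reagents that add atoms: none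
Why: DDQ oxidative cyclisation of a 2'-hydroxyisoflavone (dehydrogenative C2–O bond formation, helped by the free 4'-OH through a quinone-methide-type cation at C2) is the established way to coumaronochromones; only the 2'-OH can reach C2, and ring A has no free phenol for DDQ to attack.

Step 11
Reactants: 14 4'-hydroxy-7,5'-bis(methoxymethoxy)-5-(prenyloxy)coumaronochromone
Product: 15 7,5'-bis(methoxymethoxy)-5-(prenyloxy)coumaronochromone carrying a 2,2-dimethyl-2H-pyran ring fused at C3'–C4' (oxygen on C4')
Conditions: 3-methylbut-2-enal, ethylenediammonium diacetate (EDDA, cat.), toluene, 110 °C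
Reagents that add atoms: 3-methylbut-2-enal (prenal), CC(C)=CC=O
Why: amine-catalysed condensation of the phenol with prenal followed by oxa-6π electrocyclisation (formal [3+3] chromene annulation) should occur at C3', the only free position ortho to the single free hydroxyl and activated by two oxygen substituents.

Step 12
Reactants: 15 7,5'-bis(methoxymethoxy)-5-(prenyloxy)coumaronochromone carrying the C3'–C4' dimethylpyran ring
Product: 18 5-hydroxy-7,5'-bis(methoxymethoxy)-8-prenyl chromene-fused coumaronochromone, via ortho-dienone 16 (not isolated), via para-dienone 17 (not isolated)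
Conditions: Eu(fod)3 (10 mol %), CHCl3, 60 °C
Reagents that add atoms: none
Why: Eu(fod)3-catalysed aromatic Claisen rearrangement of the chelating 5-O-prenyl ether to C6, Cope shift to C8 and enolisation (para-Claisen–Cope rearrangement, precedented for 5-O-prenyl flavones and isoflavones) should give the 8-prenyl phenol and free the 5-OH next to the unsubstituted C6.

Step 13
Reactants: 18 5-hydroxy-7,5'-bis(methoxymethoxy)-8-prenyl chromene-fused coumaronochromone; 19 2-methylpropene (isobutene)
Product: 22 7,5'-bis(methoxymethyl) ether of the target, via Mannich base 20 (not isolated), via o-quinone methide 21 (not isolated)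
Conditions: CH2=NMe2+ I− (1.2 equiv), MeCN, 50 °C; then isobutene (condensed, large excess), sealed pressure vessel, 90 °C, high dilution
Reagents that add atoms: N,N-dimethylmethyleneiminium iodide, C=[N+](C)C.[I-]
Why: Electrophilic aminomethylation (Mannich reaction) of 18 at C6 gives the Mannich base 20 as its hydroiodide, which on heating loses dimethylammonium iodide to the o-quinone methide 21 (C5=O, C6=CH2), and 21 is trapped by isobutene in an inverse-electron-demand oxa-Diels–Alder reaction that forms the C6CH2–CH2 and O5–C(CH3)2 bonds together. The closest known reaction type is the generation of acylphloroglucinol o-quinone methides from formaldehyde equivalents or phenolic Mannich bases and their [4+2] capture by 1,1-disubstituted alkenes. Ring F is closed by this intermolecular [4+2] cycloaddition (concerted but asynchronous, C–C bond leading), and no stereocentre is created. The orientation follows from the polarisation of both partners: the electrophilic exocyclic CH2 of 21 bonds to the CH2 terminus of isobutene, positive charge builds up on the carbon bearing the two methyl groups, and that carbon bonds to O5. Site selectivity rests on the substrate: C6 is the only free carbon of ring A, O7 is capped and C8 is blocked, so the quinone methide can only form across C5/C6 and close through O5, while ring B has no free phenol. Capture of 21 by the chromene or prenyl double bond of a second molecule and re-addition of the amine are held back by dilution, the large excess of isobutene and the departure of the amine as its non-nucleophilic hydroiodide.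

Step 14
Reactants: 22 7,5'-bis(methoxymethyl) ether of the target
Product: 23 target (CNP0081330.0)
Conditions: 3 M HCl (aq.), MeOH, rt to 40 °C
Reagents that add atoms: none
Why: acid-catalysed acetal exchange (MOM ether cleavage) in methanol should free both phenols under conditions mild enough for the prenyl group, the chromene and the dihydropyran ring.

**Compound list**
1 | 2,4,6-trihydroxyacetophenone | CC(=O)c1c(O)cc(O)cc1O | starting material
2 | 1-[2,6-dihydroxy-4-(methoxymethoxy)phenyl]ethanone | CC(=O)c1c(O)cc(OCOC)cc1O | intermediate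
3 | (E)-1-[2,6-dihydroxy-4-(methoxymethoxy)phenyl]-3-(dimethylamino)prop-2-en-1-one | CN(C)/C=C/C(=O)c1c(O)cc(OCOC)cc1O | intermediate
4 | 5-hydroxy-3-iodo-7-(methoxymethoxy)-4H-chromen-4-one | COCOc1cc(O)c2c(=O)c(I)coc2c1 | intermediate
5 | 3-iodo-7-(methoxymethoxy)-5-[(3-methylbut-2-en-1-yl)oxy]-4H-chromen-4-one | COCOc1cc(OCC=C(C)C)c2c(=O)c(I)coc2c1 | intermediate
6 | 5-bromo-2,4-dihydroxybenzaldehyde | O=Cc1cc(Br)c(O)cc1O | starting material
7 | 5-bromo-2,4-bis[(tert-butyldimethylsilyl)oxy]benzaldehyde | O=Cc1cc(Br)c(O[Si](C)(C)C(C)(C)C)cc1O[Si](C)(C)C(C)(C)C | intermediate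
8 | 5-bromo-2,4-bis[(tert-butyldimethylsilyl)oxy]phenyl formate | O=COc1cc(Br)c(O[Si](C)(C)C(C)(C)C)cc1O[Si](C)(C)C(C)(C)C | intermediate
9 | 5-bromo-2,4-bis[(tert-butyldimethylsilyl)oxy]phenol | Oc1cc(Br)c(O[Si](C)(C)C(C)(C)C)cc1O[Si](C)(C)C(C)(C)C | intermediate
10 | 1-bromo-2,4-bis[(tert-butyldimethylsilyl)oxy]-5-(methoxymethoxy)benzene | COCOc1cc(Br)c(O[Si](C)(C)C(C)(C)C)cc1O[Si](C)(C)C(C)(C)C | intermediate
11 | 2-{2,4-bis[(tert-butyldimethylsilyl)oxy]-5-(methoxymethoxy)phenyl}-4,4,5,5-tetramethyl-1,3,2-dioxaborolane | COCOc1cc(B2OC(C)(C)C(C)(C)O2)c(O[Si](C)(C)C(C)(C)C)cc1O[Si](C)(C)C(C)(C)C | intermediate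
12 | 3-{2,4-bis[(tert-butyldimethylsilyl)oxy]-5-(methoxymethoxy)phenyl}-7-(methoxymethoxy)-5-(prenyloxy)-4H-chromen-4-one | COCOc1cc(OCC=C(C)C)c2c(=O)c(-c3cc(OCOC)c(O[Si](C)(C)C(C)(C)C)cc3O[Si](C)(C)C(C)(C)C)coc2c1 | intermediate
13 | 3-[2,4-dihydroxy-5-(methoxymethoxy)phenyl]-7-(methoxymethoxy)-5-(prenyloxy)-4H-chromen-4-one | COCOc1cc(OCC=C(C)C)c2c(=O)c(-c3cc(OCOC)c(O)cc3O)coc2c1 | intermediate
14 | 4'-hydroxy-7,5'-bis(methoxymethoxy)-5-(prenyloxy)coumaronochromone | CC(C)=CCOc1cc(OCOC)cc2oc3oc4cc(O)c(OCOC)cc4c3c(=O)c12 | intermediate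
15 | 7,5'-bis(methoxymethoxy)-5-(prenyloxy)coumaronochromone with a 2,2-dimethyl-2H-pyran ring fused at C3'–C4' (oxygen on C4') | CC(C)=CCOc1cc(OCOC)cc2oc3oc4c5C=CC(C)(C)Oc5c(OCOC)cc4c3c(=O)c12 | intermediate
16 | ortho-dienone: 6-(2-methylbut-3-en-2-yl)-5-oxo-5,6-dihydro form of 15 after the Claisen shift | C=CC(C)(C)C1C(=O)C2=C(C=C1OCOC)Oc1oc3c4C=CC(C)(C)Oc4c(OCOC)cc3c1C2=O | intermediate
17 | para-dienone: 8-prenyl-5-oxo-5,8-dihydro form after the Cope shift | CC(C)=CCC1C(OCOC)=CC(=O)C2=C1Oc1oc3c4C=CC(C)(C)Oc4c(OCOC)cc3c1C2=O | intermediate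
18 | 5-hydroxy-7,5'-bis(methoxymethoxy)-8-prenyl coumaronochromone with the C3'–C4' dimethylpyran ring | CC(C)=CCc1c(OCOC)cc(O)c2c(=O)c3c(oc12)oc1c2C=CC(C)(C)Oc2c(OCOC)cc13 | intermediate
19 | 2-methylpropene (isobutene) | CC(C)=C | starting material
20 | Mannich base: 6-[(dimethylamino)methyl] derivative of 18 (present as hydroiodide) | CC(C)=CCc1c(OCOC)c(CN(C)C)c(O)c2c(=O)c3c(oc12)oc1c2C=CC(C)(C)Oc2c(OCOC)cc13 | intermediate
21 | o-quinone methide: 6-methylidene-5-oxo form derived from 20 | CC(C)=CCC1=C(OCOC)C(=C)C(=O)C2=C1Oc1oc3c4C=CC(C)(C)Oc4c(OCOC)cc3c1C2=O | intermediate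
22 | 7,5'-bis(methoxymethyl) ether of the target | CC(C)=CCc1c(OCOC)c2c(c3c(=O)c4c(oc13)oc1c3c(c(OCOC)cc14)OC(C)(C)C=C3)OC(C)(C)CC2 | intermediate
23 | target CNP0081330.0: 7,5'-dihydroxy-8-prenyl coumaronochromone with a 2,2-dimethyl-3,4-dihydro-2H-pyran ring at C5(O)–C6 and a 2,2-dimethyl-2H-pyran ring at C3'–C4'(O) | CC(C)=CCc1c(O)c2c(c3c(=O)c4c(oc13)oc1c3c(c(O)cc14)OC(C)(C)C=C3)OC(C)(C)CC2 | target

**Step count and risks**

Total steps: 14. Longest linear sequence: 10 steps (1 → 2 → 3 → 4 → 5 → 13 → 14 → 15 → 18 → 22 → 23; the ring-B branch from 6 is equally long).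

Steps most likely to fail:

1. Step 13 (key step). The o-quinone methide may be consumed by cycloaddition with the chromene or prenyl double bond of a second molecule before the weakly nucleophilic isobutene captures it, or the aminomethylation of the chelated phenol may stall. Fallback, setting out from 18 and returning at 22, builds the ring in the opposite order (C6–C bond first, O5–C bond last). Compound 18 is O-alkylated with prenyl bromide and K2CO3 in DMF to the 5-O-prenyl ether of 18 F1. A [1,3]-shift of the prenyl group on magnesium silicate (MgSiO3) in warm toluene moves it to the only free ortho position and gives the 6,8-diprenyl-5-hydroxy compound F2. Acid-catalysed Markovnikov 6-endo hydroalkoxylation of the C6 prenyl group by the 5-OH (TsOH·H2O cat., CH2Cl2, rt) then closes ring F to 22; the C8 prenyl group has no free neighbouring hydroxyl and should stay open.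

2. Step 10. Over-oxidation of the very electron-rich ring B to a quinone may outrun the ring closure. Fallback, setting out from 2 and returning at 14, closes the furan without an oxidant by addition–elimination at C2. Compound 2 is condensed with CS2 (NaH, THF) to 4,5-dihydroxy-7-(methoxymethoxy)-2H-chromene-2-thione F3. S-Methylation (MeI, K2CO3, acetone) gives 5-hydroxy-7-(methoxymethoxy)-2-(methylsulfanyl)-4H-chromen-4-one F4. Iodination at the nucleophilic C3 (N-iodosuccinimide, MeCN) gives the 3-iodo-2-(methylsulfanyl)chromone F5, and O-prenylation (prenyl bromide, K2CO3, DMF) gives its 5-O-prenyl ether F6. Suzuki–Miyaura coupling with 11 (Pd(dppf)Cl2, K2CO3, dioxane/H2O) gives the bis-silyl 2-(methylsulfanyl)isoflavone F7. K2CO3/MeOH then removes the silyl groups, and the 2'-phenoxide displaces methanethiolate at C2 to give 14.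

3. Step 11. Condensation at the hindered C3' position between two oxygen-bearing carbons may be slow, and during prolonged heating the 5-O-prenyl ether may begin to rearrange. Fallback, setting out from 14 and returning at 15, makes the O–C bond first. The 4'-OH is alkylated with 3-chloro-3-methylbut-1-yne (K2CO3, KI, CuI cat., acetone, 55 °C) to the 4'-O-(2-methylbut-3-yn-2-yl) ether F8. PtCl4-catalysed 6-endo hydroarylation in 1,4-dioxane at rt then closes the chromene at C3', the only free ortho position, to give 15.

**Further compounds**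
F1 | step 13 | 5-O-prenyl ether of 18 | CC(C)=CCc1c(OCOC)cc(OCC=C(C)C)c2c(=O)c3c(oc12)oc1c2C=CC(C)(C)Oc2c(OCOC)cc13
F2 | step 13 | 6,8-diprenyl-5-hydroxy analogue of 18 | CC(C)=CCc1c(OCOC)c(CC=C(C)C)c(O)c2c(=O)c3c(oc12)oc1c2C=CC(C)(C)Oc2c(OCOC)cc13
F3 | step 10 | 4,5-dihydroxy-7-(methoxymethoxy)-2H-chromene-2-thione | COCOc1cc(O)c2c(O)cc(=S)oc2c1
F4 | step 10 | 5-hydroxy-7-(methoxymethoxy)-2-(methylsulfanyl)-4H-chromen-4-one | COCOc1cc(O)c2c(=O)cc(SC)oc2c1
F5 | step 10 | 5-hydroxy-3-iodo-7-(methoxymethoxy)-2-(methylsulfanyl)-4H-chromen-4-one | COCOc1cc(O)c2c(=O)c(I)c(SC)oc2c1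
F6 | step 10 | 3-iodo-7-(methoxymethoxy)-2-(methylsulfanyl)-5-(prenyloxy)-4H-chromen-4-one | COCOc1cc(OCC=C(C)C)c2c(=O)c(I)c(SC)oc2c1
F7 | step 10 | 3-{2,4-bis[(tert-butyldimethylsilyl)oxy]-5-(methoxymethoxy)phenyl}-7-(methoxymethoxy)-2-(methylsulfanyl)-5-(prenyloxy)-4H-chromen-4-one | COCOc1cc(OCC=C(C)C)c2c(=O)c(-c3cc(OCOC)c(O[Si](C)(C)C(C)(C)C)cc3O[Si](C)(C)C(C)(C)C)c(SC)oc2c1
F8 | step 11 | 4'-O-(2-methylbut-3-yn-2-yl) ether of 14 | CC(C)=CCOc1cc(OCOC)cc2oc3oc4cc(OC(C)(C)C#C)c(OCOC)cc4c3c(=O)c12
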